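## Retrosynthetic overview
1. Tuberatolide B ⇒ (desilylation, separation of the C2 epimers) ⇒ silyl-protected chromene–butenolide **16**.
2. **16** ⇒ (E-selective cross-metathesis) ⇒ methallyl butenolide **6** + 2-(3-butenyl)chromene **15**.
3. **6** ⇒ (radical deoxygenative isopropenylation of the chiral primary alcohol, the key step; Negishi α-alkylation) ⇒ commercial (S)-5-hydroxymethylbutenolide **1**. The butenolide ring and its γ-centre come from the chiral pool.
4. **15** ⇒ (propargyl aryl ether Claisen/6π-oxa-electrocyclisation) ⇒ phenol **10** + tertiary propargylic chloride **13**. Phenol **10** comes from o-cresol and **13** from hex-5-en-2-one. The chromene ring forms in step 10.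

Assumptions:
- (S)-5-(hydroxymethyl)-2(5H)-furanone is commercially available.
- The C2 quaternary centre is formed non-selectively in step 10, so the two C2 epimers form (tuberatolide B is the (2S) epimer). They are separated in step 12 and the (2S) epimer is assigned by comparison with literature data.

---

## Route

**Step 1**
Reactants: **1** (S)-5-(hydroxymethyl)furan-2(5H)-one
Product: **2** (S)-3-iodo-5-(hydroxymethyl)furan-2(5H)-one
Conditions: I2, pyridine, CH2Cl2, 0 °C → rt
Reagents that add atoms: iodine, II
Why: α-Iodination of the butenolide proceeds by iodine addition to the enone followed by pyridine-mediated elimination (Johnson iodination). The γ-centre is untouched and no new stereocentre forms.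

**Step 2**
Reactants: **2**; **3** 5-bromo-2-methylpent-2-ene (converted in situ to the alkylzinc)
Product: **4** (S)-5-(hydroxymethyl)-3-(4-methylpent-3-en-1-yl)furan-2(5H)-one
Conditions: **3**, Zn, LiCl, THF, 50 °C; then **2**, Pd-PEPPSI-IPr, THF, rt
Reagents that add atoms: none (the alkyl group comes from **3**)
Why: Negishi sp2–sp3 coupling installs the α-chain. Excess zinc reagent covers the free OH, and the γ-stereocentre is not involved.

**Step 3**
Reactants: **4**; **5** 2-bromopropene
Product: **6** (R)-5-(2-methylallyl)-3-(4-methylpent-3-en-1-yl)furan-2(5H)-one
Conditions: (i) 3-methylbenzoxazolium triflate, pyridine, MeCN, rt; (ii) Ir[dF(CF3)ppy]2(dtbbpy)PF6 (1 mol%), NiCl2·dtbbpy (10 mol%), **5** (3 equiv), blue LEDs, MeCN, rt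
Reagents that add atoms: 2-bromopropene, C=C(C)Br
Why: Proposed new method: alcohol **4** forms an NHC–alcohol adduct (benzoxazolium–O–CH2R). Photoexcited Ir(III) oxidises the adduct and C–O fragmentation releases the primary radical •CH2–C5 plus benzoxazolone. Ni(0) and isopropenyl bromide give an isopropenyl-Ni(II) species that captures the radical and reductively eliminates to the methallyl C–C bond. The closest known reaction is the NHC-mediated deoxygenative Ni/photoredox arylation of alcohols. The radical sits on the exocyclic carbon, so the γ-centre is not touched (the descriptor changes from S to R only because CIP priorities change). A 1,2-acyloxy shift is geometrically impossible in the lactone ring.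

**Step 4**
Reactants: **7** o-cresol
Product: **8** 2-methyl-1,4-benzoquinone
Conditions: (KSO3)2NO•, KH2PO4 (aq.), acetone/H2O, rt
Reagents that add atoms: water as the O source, O; Fremy's salt, [K+].[K+].[O-]S(=O)(=O)N([O])S(=O)(=O)[O-]
Why: Teuber oxidation of a para-unsubstituted phenol to the p-quinone; the new para-oxygen comes from water.

**Step 5**
Reactants: **8**
Product: **9** 2-methylbenzene-1,4-diol
Conditions: Na2S2O4, Et2O/H2O, rt
Reagents that add atoms: none
Why: Dithionite reduction of the quinone to the hydroquinone.

**Step 6**
Reactants: **9**
Product: **10** 4-(tert-butyldimethylsilyloxy)-2-methylphenol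
Conditions: TBSCl (1.0 equiv), imidazole, DMF, 0 °C → rt
Reagents that add atoms: TBSCl, CC(C)(C)[Si](C)(C)Cl
Why: Silylation goes at the less hindered OH para to the methyl group. The free OH flanked by the methyl group will become the chromene ring oxygen, and the single free ortho position (C6) is what the Claisen step will use.

**Step 7**
Reactants: **11** hex-5-en-2-one
Product: **12** 3-methylhept-6-en-1-yn-3-ol (racemic)
Conditions: HC≡CMgBr, THF, 0 °C → rt
Reagents that add atoms: ethynylmagnesium bromide, C#C[Mg]Br
Why: 1,2-Addition of the acetylide to the ketone. The carbinol centre is racemic and is destroyed in step 8.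

**Step 8**
Reactants: **12**
Product: **13** 3-chloro-3-methylhept-6-en-1-yne
Conditions: conc. HCl, CaCl2, CuCl (cat.), 0 °C
Reagents that add atoms: hydrogen chloride, Cl
Why: Cu(I)-assisted SN1-type chlorination of a tertiary propargylic alcohol (the standard route to 3-chloro-3-methylbutyne analogues). The centre is planar and stays racemic.

**Step 9**
Reactants: **10**; **13**
Product: **14** aryl propargyl ether, C#CC(C)(CCC=C)Oc1ccc(O[Si](C)(C)C(C)(C)C)cc1C
Conditions: K2CO3, KI, CuI (cat.), acetone, reflux
Reagents that add atoms: none
Why: Cu-assisted O-propargylation of the phenol with a tertiary propargylic chloride (as in precocene syntheses). The centre is racemic.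

**Step 10**
Reactants: **14**
Product: **15** 2-(but-3-en-1-yl)-2,8-dimethyl-6-(TBS-oxy)-2H-chromene (racemic at C2)
Conditions: PhNEt2, 210 °C
Reagents that add atoms: none
Why: Aromatic propargyl Claisen rearrangement, then enolisation, 1,5-H shift and 6π-oxa-electrocyclisation, builds the 2,2-disubstituted 2H-chromene. Only C6 of the phenol is free, which fixes the regiochemistry. C2 forms with no facial control, giving both epimers after step 11.

**Step 11**
Reactants: **6**; **15**
Product: **16** silyl-protected tuberatolide (E-alkene; C2 epimer mixture)
Conditions: Hoveyda–Grubbs II (7 mol%), p-benzoquinone (10 mol%), CH2Cl2, 40 °C, **6** (2.5 equiv)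
Reagents that add atoms: none (ethylene is lost)
Why: Cross-metathesis of the terminal alkene of **15** with the 1,1-disubstituted alkene of **6** gives the trisubstituted alkene, with thermodynamic E preference and ethylene release as the driving force. The butenolide, the prenyl terminus and the cyclic chromene alkene are unreactive.

**Step 12**
Reactants: **16**
Product: **17** tuberatolide B
Conditions: Et3N·3HF, THF, rt; then semi-preparative HPLC
Reagents that add atoms: none
Why: Mild fluoride removes the aryl TBS ether without base-induced γ-epimerisation. HPLC separates the C2 epimers (and any minor Z isomer) to give the (2S,5′R) diastereomer. This is where the C2 configuration of the target is fixed; the γ-centre comes from **1**.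

---

## Compound list
1 | (S)-5-(hydroxymethyl)furan-2(5H)-one | O=C1C=C[C@@H](CO)O1 | starting material
2 | (S)-3-iodo-5-(hydroxymethyl)furan-2(5H)-one | O=C1C(I)=C[C@@H](CO)O1 | intermediate
3 | 5-bromo-2-methylpent-2-ene | CC(C)=CCCBr | starting material
4 | (S)-5-(hydroxymethyl)-3-(4-methylpent-3-en-1-yl)furan-2(5H)-one | CC(C)=CCCC1=C[C@@H](CO)OC1=O | intermediate
5 | 2-bromopropene | C=C(C)Br | starting material
6 | (R)-5-(2-methylallyl)-3-(4-methylpent-3-en-1-yl)furan-2(5H)-one | CC(C)=CCCC1=C[C@@H](CC(C)=C)OC1=O | intermediate
7 | o-cresol | Cc1ccccc1O | starting material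
8 | 2-methyl-1,4-benzoquinone | CC1=CC(=O)C=CC1=O | intermediate
9 | 2-methylbenzene-1,4-diol | Cc1cc(O)ccc1O | intermediate
10 | 4-(tert-butyldimethylsilyloxy)-2-methylphenol | Cc1cc(O[Si](C)(C)C(C)(C)C)ccc1O | intermediate
11 | hex-5-en-2-one | CC(=O)CCC=C | starting material
12 | 3-methylhept-6-en-1-yn-3-ol | C#CC(C)(O)CCC=C | intermediate
13 | 3-chloro-3-methylhept-6-en-1-yne | C#CC(C)(Cl)CCC=C | intermediate
14 | aryl propargyl ether | C#CC(C)(CCC=C)Oc1ccc(O[Si](C)(C)C(C)(C)C)cc1C | intermediate
15 | 2-(but-3-en-1-yl)-2,8-dimethyl-6-(TBS-oxy)-2H-chromene (racemic) | C=CCCC1(C)C=Cc2cc(O[Si](C)(C)C(C)(C)C)cc(C)c2O1 | intermediate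
16 | silyl-protected tuberatolide (C2 epimers) | CC(C)=CCCC1=C[C@@H](C/C(C)=C/CCC2(C)C=Cc3cc(O[Si](C)(C)C(C)(C)C)cc(C)c3O2)OC1=O | intermediate
17 | tuberatolide B | CC(C)=CCCC1=C[C@@H](C/C(C)=C/CC[C@@]2(C)C=Cc3cc(O)cc(C)c3O2)OC1=O | target

---

**Total steps:** 12.
**Longest linear sequence:** 7 (o-cresol → 8 → 9 → 10 → 14 → 15 → 16 → 17).

**Three steps most likely to fail**
1. **Step 3 (radical deoxygenative isopropenylation).** The γ-CH2 radical or its activated adduct could eliminate to protoanemonin-type species, undergo 3-exo cyclisation onto the butenolide, or reduce the butenolide. *Fallback (different approach):* work on the saturated lactone instead. Appel-iodinate (S)-5-(hydroxymethyl)dihydrofuranone, couple the alkyl iodide with 2-bromopropene under Ni reductive conditions, then install the α-chain by enolate alkylation and introduce the butenolide unsaturation last (Se-based dehydrogenation).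
2. **Step 10 (C2 formed without control, then separated).** The yield is capped at about 50% per epimer, and the Claisen step at 210 °C may also convert the pendant alkene. *Fallback (different approach):* build C2 enantioselectively by Pd-catalysed asymmetric allylic etherification of phenol **10** with isoprene monoepoxide, then close the chromene by RCM with an ortho-vinyl group and elongate the CH2OH-derived chain.
3. **Step 11 (cross-metathesis with a 1,1-disubstituted alkene).** Conversion may be low, E/Z selectivity moderate, and homodimerisation of **15** competes. *Fallback (different approach):* form the E-alkene earlier. Use Zr-catalysed carboalumination of a propargyl-substituted lactone to give the (E)-alkenyl iodide, and couple it with a chromene–CH2CH2–I fragment by Ni-catalysed reductive cross-coupling.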